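**Plan**
1. Retrosynthetic cuts, in order: the two benzyl ethers and the carbinol C–H of the side chain (ketone reduction); the ring C–carbonyl bond (aryllithium plus N-methoxy-N-methylamide); the aryl ether O–CH(CH3) bond (Mitsunobu); the C3 and C4 methyl groups back to CO2Me and CH2OSi; the oxolane across C2–C3 and O1–C5 into aldehyde 9 and cyclopropane 7; the cyclopropane into enal 3 and bromomalonate 4.
2. Enabling feature: in the oxolane, O1 lies between two benzylic carbons. C5 carries the electron-rich ring B and stands 1,3 to C3, so C3–C4–C5 can be a donor–acceptor cyclopropane (C3 as malonate carbon) and O1=C2 an aldehyde of ring A.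
3. Forward order: the cyclopropane is made first by an organocatalytic Michael-initiated ring closure. The oxolane then arises in one (3+2) annulation whose ring-closing event is C2–C3 bond formation. The ester and silyloxymethyl groups are taken down to the two methyls, and the ring C side chain is joined last through the ring A phenol.
4. Stereochemistry: C4 and C5 come from the catalyst-set cyclopropane (C5 by SN2 inversion, C4 unchanged), C2 from the cis-2,5 ring closure, and C3 from thermodynamic equilibration of the ester. The ether-bearing side-chain carbon comes from (S)-lactate with Mitsunobu inversion, the carbinol carbon from Felkin–Anh hydride addition.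

Key step: step 6

Numbering used in the names: oxolane O1, C2 (bears ring A, the aryl ring that carries the ether side chain), C3, C4, C5 (bears ring B); ring C is the aryl ring of the side chain.
Assumption: compounds 1, 2, 4, 8, 19, 22 and (R)-2-[diphenyl(trimethylsilyloxy)methyl]pyrrolidine are taken as commercial.

**Step 1**
Reactants: 1 4-(benzyloxy)-3-methoxybenzaldehyde; 2 (triphenylphosphoranylidene)acetaldehyde
Product: 3 (2E)-3-[4-(benzyloxy)-3-methoxyphenyl]prop-2-enal
Conditions: 2 (1.2 equiv), toluene, 80 °C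
Reagents that add atoms: none
Why: Wittig olefination with the stabilised formylmethylene ylide should give the E-enal.

**Step 2**
Reactants: 3 enal; 4 dimethyl 2-bromopropanedioate
Product: 5 dimethyl (2R,3S)-2-[4-(benzyloxy)-3-methoxyphenyl]-3-formylcyclopropane-1,1-dicarboxylate
Conditions: 4 (1.2 equiv), (R)-2-[diphenyl(trimethylsilyloxy)methyl]pyrrolidine (20 mol %), 2,6-lutidine (1.1 equiv), CH2Cl2, 0 °C
Reagents that add atoms: none
Why: Organocatalytic Michael-initiated ring closure (iminium then enamine): the diphenyl(silyloxy)methyl group of the (R)-catalyst shields one face of the E-iminium ion, so bromomalonate adds to the open face of the β-carbon and the enamine closes the ring by 3-exo-tet displacement of bromide, trans to the aryl group.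

**Step 3**
Reactants: 5 formylcyclopropane
Product: 6 dimethyl (2R,3S)-2-[4-(benzyloxy)-3-methoxyphenyl]-3-(hydroxymethyl)cyclopropane-1,1-dicarboxylate
Conditions: NaBH4, MeOH/CH2Cl2, −40 °C; aqueous NH4Cl quench; crude alcohol taken into step 4 at once
Reagents that add atoms: none
Why: Borohydride reduction is chemoselective for the aldehyde over the geminal diester, and low temperature with a neutral quench should keep the cis hydroxymethyl/ester pair from lactonising.

**Step 4**
Reactants: 6 hydroxymethylcyclopropane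
Product: 7 dimethyl (2R,3S)-2-[4-(benzyloxy)-3-methoxyphenyl]-3-{[(tert-butyldiphenylsilyl)oxy]methyl}cyclopropane-1,1-dicarboxylate
Conditions: TBDPSCl, imidazole, CH2Cl2, 0 °C to rt
Reagents that add atoms: tert-butyl(chloro)diphenylsilane CC(C)(C)[Si](Cl)(c1ccccc1)c1ccccc1
Why: Standard silylation of a primary alcohol; the bulky silyl ether blocks lactonisation and should tolerate the Lewis acid, hot wet DMSO, methoxide and hydride used later.

**Step 5**
Reactants: 8 vanillin
Product: 9 3-methoxy-4-(prop-2-en-1-yloxy)benzaldehyde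
Conditions: allyl bromide, K2CO3, acetone, reflux
Reagents that add atoms: allyl bromide C=CCBr
Why: Williamson etherification of the phenoxide; allyl is chosen because it can be removed later without touching the benzyl ether.

**Step 6**
Reactants: 7 silyloxymethyl cyclopropane diester; 9 O-allylvanillin
Product: 11 dimethyl (2S,4S,5S)-5-[4-(benzyloxy)-3-methoxyphenyl]-4-{[(tert-butyldiphenylsilyl)oxy]methyl}-2-[3-methoxy-4-(prop-2-en-1-yloxy)phenyl]oxolane-3,3-dicarboxylate, via oxocarbenium malonate zwitterion 10 (not isolated)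
Conditions: AlCl3 (20 mol %), 9 (3 equiv), CH2Cl2, 0 °C to rt
Reagents that add atoms: none
Why: AlCl3 chelates the geminal diester of 7 and the aldehyde oxygen of 9 opens the activated ring by SN2 attack at the benzylic carbon with inversion, giving zwitterion 10; after rotation about the C4–C5 bond the malonate carbon attacks the oxocarbenium carbon and closes the oxolane by forming C2–C3. The closest known reaction type is the Lewis-acid-catalysed formal (3+2) annulation of aryl donor–acceptor cyclopropane-1,1-diesters with aldehydes, which has precedent for trans-2,3-disubstituted aryl cyclopropanes. The ring closes in a 5-(enolexo)-endo-trig aldol-type mode, feasible here because the electrophile is a cationic C=O+ unit that the enolate reaches through an envelope transition state. C5 is controlled by the cyclopropane stereocentre through inversion, C4 is carried over unchanged, and C2 is set in the closure, where an envelope with both aryl groups pseudo-equatorial gives the 2,5-cis oxolane; C3 is not yet stereogenic. The step needs SN2 opening rather than ionisation to a free benzylic cation, and attack at the aryl-bearing carbon rather than the silyloxymethyl-bearing one. The para-alkoxyaryl donor directs the regiochemistry, the tight ion pair at low temperature in CH2Cl2 preserves the stereochemistry, and the non-epimerisable C4 centre means any leakage gives a separable diastereomer, not the enantiomer.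

**Step 7**
Reactants: 11 oxolane-3,3-diester
Product: 13 methyl (2R,3R,4S,5S)-5-[4-(benzyloxy)-3-methoxyphenyl]-4-{[(tert-butyldiphenylsilyl)oxy]methyl}-2-[3-methoxy-4-(prop-2-en-1-yloxy)phenyl]oxolane-3-carboxylate, via C3-epimeric monoester mixture 12 (not isolated)
Conditions: LiCl, H2O, DMSO, 150 °C; extractive work-up; then NaOMe (0.3 equiv), MeOH, rt to 40 °C
Reagents that add atoms: none
Why: Krapcho dealkoxycarbonylation (chloride SN2 at an ester methyl, then loss of CO2) removes one ester, and methoxide equilibration of the enolisable C3 centre should place the remaining ester trans to both the C2 aryl and the C4 substituent, the only arrangement that avoids an all-cis oxolane.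

**Step 8**
Reactants: 13 oxolane-3-carboxylate
Product: 14 [(2R,3S,4S,5S)-5-[4-(benzyloxy)-3-methoxyphenyl]-4-{[(tert-butyldiphenylsilyl)oxy]methyl}-2-[3-methoxy-4-(prop-2-en-1-yloxy)phenyl]oxolan-3-yl]methanol
Conditions: LiAlH4, THF, 0 °C
Reagents that add atoms: none
Why: Hydride reduction of the ester to the primary alcohol; no epimerisable centre remains and the silyl, allyl and benzyl ethers are inert.

**Step 9**
Reactants: 14 mono-silylated diol
Product: 15 [(2R,3S,4S,5S)-5-[4-(benzyloxy)-3-methoxyphenyl]-2-[3-methoxy-4-(prop-2-en-1-yloxy)phenyl]oxolane-3,4-diyl]dimethanol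
Conditions: TBAF, THF, rt
Reagents that add atoms: none
Why: Fluoride-mediated desilylation frees the second primary alcohol without touching the aryl ethers.

**Step 10**
Reactants: 15 diol
Product: 16 [(2R,3S,4S,5S)-5-[4-(benzyloxy)-3-methoxyphenyl]-2-[3-methoxy-4-(prop-2-en-1-yloxy)phenyl]oxolane-3,4-diyl]bis(methylene) dimethanesulfonate
Conditions: MsCl, Et3N, CH2Cl2, 0 °C
Reagents that add atoms: methanesulfonyl chloride CS(=O)(=O)Cl
Why: Sulfonylation activates both primary alcohols for hydride displacement.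

**Step 11**
Reactants: 16 dimesylate
Product: 17 (2R,3R,4R,5S)-5-[4-(benzyloxy)-3-methoxyphenyl]-2-[3-methoxy-4-(prop-2-en-1-yloxy)phenyl]-3,4-dimethyloxolane
Conditions: LiEt3BH, THF, 0 °C to 60 °C
Reagents that add atoms: none
Why: SN2 displacement of the two primary mesylates by hydride gives both methyl groups without touching a stereocentre, a standard diol-to-dimethyl sequence for oxolane lignans.

**Step 12**
Reactants: 17 allyl ether
Product: 18 4-[(2R,3R,4R,5S)-5-[4-(benzyloxy)-3-methoxyphenyl]-3,4-dimethyloxolan-2-yl]-2-methoxyphenol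
Conditions: Pd(PPh3)4 (5 mol %), morpholine, THF, rt
Reagents that add atoms: none
Why: Tsuji–Trost-type deallylation: zerovalent palladium ionises the allyl aryl ether to a π-allyl complex that morpholine captures, leaving the benzyl ether intact.

**Step 13**
Reactants: 19 ethyl (2S)-2-hydroxypropanoate
Product: 20 (2S)-2-hydroxy-N-methoxy-N-methylpropanamide
Conditions: MeNHOMe·HCl, i-PrMgCl, THF, −20 to 0 °C
Reagents that add atoms: N,O-dimethylhydroxylamine hydrochloride CNOC.Cl
Why: Aminolysis of the ester by the chloromagnesium amide (Weinreb amide formation); the magnesium alkoxide of the free hydroxyl protects the stereocentre from enolisation.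

**Step 14**
Reactants: 18 ring A phenol; 20 (S)-lactamide
Product: 21 (2R)-2-{4-[(2R,3R,4R,5S)-5-[4-(benzyloxy)-3-methoxyphenyl]-3,4-dimethyloxolan-2-yl]-2-methoxyphenoxy}-N-methoxy-N-methylpropanamide
Conditions: PPh3, DIAD, THF, 0 °C to rt
Reagents that add atoms: none
Why: Mitsunobu etherification: the phenoxide displaces the activated secondary alcohol by SN2 with inversion, turning (S) into (R) at the ether-bearing carbon.

**Step 15**
Reactants: 21 aryloxy amide; 22 1-(benzyloxy)-4-bromo-2-methoxybenzene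
Product: 24 (2R)-1-[4-(benzyloxy)-3-methoxyphenyl]-2-{4-[(2R,3R,4R,5S)-5-[4-(benzyloxy)-3-methoxyphenyl]-3,4-dimethyloxolan-2-yl]-2-methoxyphenoxy}propan-1-one, via aryllithium 23 (not isolated)
Conditions: 22, n-BuLi, THF, −78 °C; then 21, −78 °C; aqueous NH4Cl
Reagents that add atoms: none
Why: Bromine–lithium exchange followed by Weinreb ketone synthesis; the chelated tetrahedral adduct stops the addition at the ketone stage and keeps the α-aryloxy centre from enolising.

**Step 16**
Reactants: 24 α-aryloxy ketone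
Product: 25 (1R,2R)-1-[4-(benzyloxy)-3-methoxyphenyl]-2-{4-[(2R,3R,4R,5S)-5-[4-(benzyloxy)-3-methoxyphenyl]-3,4-dimethyloxolan-2-yl]-2-methoxyphenoxy}propan-1-ol
Conditions: NaBH4, 15-crown-5, MeOH/CH2Cl2, −40 °C
Reagents that add atoms: none
Why: Felkin–Anh addition under non-chelating conditions (the crown ether sequesters the sodium ion): with the aryloxy group anti to the incoming hydride, attack past the α-hydrogen should give the threo (1R,2R) alcohol.

**Step 17**
Reactants: 25 bis-benzyl ether
Product: 26 (1R,2R)-1-(4-hydroxy-3-methoxyphenyl)-2-{4-[(2R,3R,4R,5S)-5-(4-hydroxy-3-methoxyphenyl)-3,4-dimethyloxolan-2-yl]-2-methoxyphenoxy}propan-1-ol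
Conditions: H2 (1 atm), 10% Pd/C, EtOAc, rt, stopped after uptake of two equivalents
Reagents that add atoms: none
Why: Hydrogenolysis of the two benzyl aryl ethers under mild conditions should leave the benzylic C–O bonds of the oxolane and of the carbinol in place.

**Compound list**
1 | 4-(benzyloxy)-3-methoxybenzaldehyde | COc1cc(C=O)ccc1OCc1ccccc1 | starting material
2 | (triphenylphosphoranylidene)acetaldehyde | O=CC=P(c1ccccc1)(c1ccccc1)c1ccccc1 | starting material
3 | (2E)-3-[4-(benzyloxy)-3-methoxyphenyl]prop-2-enal | COc1cc(/C=C/C=O)ccc1OCc1ccccc1 | intermediate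
4 | dimethyl 2-bromopropanedioate | COC(=O)C(Br)C(=O)OC | starting material
5 | dimethyl (2R,3S)-2-[4-(benzyloxy)-3-methoxyphenyl]-3-formylcyclopropane-1,1-dicarboxylate | COC(=O)C1(C(=O)OC)[C@@H](c2ccc(OCc3ccccc3)c(OC)c2)[C@@H]1C=O | intermediate
6 | dimethyl (2R,3S)-2-[4-(benzyloxy)-3-methoxyphenyl]-3-(hydroxymethyl)cyclopropane-1,1-dicarboxylate | COC(=O)C1(C(=O)OC)[C@@H](c2ccc(OCc3ccccc3)c(OC)c2)[C@@H]1CO | intermediate
7 | dimethyl (2R,3S)-2-[4-(benzyloxy)-3-methoxyphenyl]-3-{[(tert-butyldiphenylsilyl)oxy]methyl}cyclopropane-1,1-dicarboxylate | COC(=O)C1(C(=O)OC)[C@@H](c2ccc(OCc3ccccc3)c(OC)c2)[C@@H]1CO[Si](c1ccccc1)(c1ccccc1)C(C)(C)C | intermediate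
8 | 4-hydroxy-3-methoxybenzaldehyde (vanillin) | COc1cc(C=O)ccc1O | starting material
9 | 3-methoxy-4-(prop-2-en-1-yloxy)benzaldehyde | C=CCOc1ccc(C=O)cc1OC | intermediate
10 | (E)-oxocarbenium malonate zwitterion from SN2 opening of 7 by 9, present as its aluminium enolate (not isolated) | C=CCOc1ccc(/C=[O+]/[C@H](c2ccc(OCc3ccccc3)c(OC)c2)[C@H](CO[Si](c2ccccc2)(c2ccccc2)C(C)(C)C)[C-](C(=O)OC)C(=O)OC)cc1OC | intermediate
11 | dimethyl (2S,4S,5S)-5-[4-(benzyloxy)-3-methoxyphenyl]-4-{[(tert-butyldiphenylsilyl)oxy]methyl}-2-[3-methoxy-4-(prop-2-en-1-yloxy)phenyl]oxolane-3,3-dicarboxylate | C=CCOc1ccc([C@@H]2O[C@H](c3ccc(OCc4ccccc4)c(OC)c3)[C@H](CO[Si](c3ccccc3)(c3ccccc3)C(C)(C)C)C2(C(=O)OC)C(=O)OC)cc1OC | intermediate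
12 | methyl (2R,4S,5S)-5-[4-(benzyloxy)-3-methoxyphenyl]-4-{[(tert-butyldiphenylsilyl)oxy]methyl}-2-[3-methoxy-4-(prop-2-en-1-yloxy)phenyl]oxolane-3-carboxylate, mixture of C3 epimers (not isolated) | C=CCOc1ccc([C@@H]2O[C@H](c3ccc(OCc4ccccc4)c(OC)c3)[C@H](CO[Si](c3ccccc3)(c3ccccc3)C(C)(C)C)C2C(=O)OC)cc1OC | intermediate
13 | methyl (2R,3R,4S,5S)-5-[4-(benzyloxy)-3-methoxyphenyl]-4-{[(tert-butyldiphenylsilyl)oxy]methyl}-2-[3-methoxy-4-(prop-2-en-1-yloxy)phenyl]oxolane-3-carboxylate | C=CCOc1ccc([C@@H]2O[C@H](c3ccc(OCc4ccccc4)c(OC)c3)[C@H](CO[Si](c3ccccc3)(c3ccccc3)C(C)(C)C)[C@H]2C(=O)OC)cc1OC | intermediate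
14 | [(2R,3S,4S,5S)-5-[4-(benzyloxy)-3-methoxyphenyl]-4-{[(tert-butyldiphenylsilyl)oxy]methyl}-2-[3-methoxy-4-(prop-2-en-1-yloxy)phenyl]oxolan-3-yl]methanol | C=CCOc1ccc([C@@H]2O[C@H](c3ccc(OCc4ccccc4)c(OC)c3)[C@H](CO[Si](c3ccccc3)(c3ccccc3)C(C)(C)C)[C@H]2CO)cc1OC | intermediate
15 | [(2R,3S,4S,5S)-5-[4-(benzyloxy)-3-methoxyphenyl]-2-[3-methoxy-4-(prop-2-en-1-yloxy)phenyl]oxolane-3,4-diyl]dimethanol | C=CCOc1ccc([C@@H]2O[C@H](c3ccc(OCc4ccccc4)c(OC)c3)[C@H](CO)[C@H]2CO)cc1OC | intermediate
16 | [(2R,3S,4S,5S)-5-[4-(benzyloxy)-3-methoxyphenyl]-2-[3-methoxy-4-(prop-2-en-1-yloxy)phenyl]oxolane-3,4-diyl]bis(methylene) dimethanesulfonate | C=CCOc1ccc([C@@H]2O[C@H](c3ccc(OCc4ccccc4)c(OC)c3)[C@H](COS(C)(=O)=O)[C@H]2COS(C)(=O)=O)cc1OC | intermediate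
17 | (2R,3R,4R,5S)-5-[4-(benzyloxy)-3-methoxyphenyl]-2-[3-methoxy-4-(prop-2-en-1-yloxy)phenyl]-3,4-dimethyloxolane | C=CCOc1ccc([C@@H]2O[C@H](c3ccc(OCc4ccccc4)c(OC)c3)[C@H](C)[C@H]2C)cc1OC | intermediate
18 | 4-[(2R,3R,4R,5S)-5-[4-(benzyloxy)-3-methoxyphenyl]-3,4-dimethyloxolan-2-yl]-2-methoxyphenol | COc1cc([C@@H]2O[C@H](c3ccc(OCc4ccccc4)c(OC)c3)[C@H](C)[C@H]2C)ccc1O | intermediate
19 | ethyl (2S)-2-hydroxypropanoate | CCOC(=O)[C@H](C)O | starting material
20 | (2S)-2-hydroxy-N-methoxy-N-methylpropanamide | C[C@H](O)C(=O)N(C)OC | intermediate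
21 | (2R)-2-{4-[(2R,3R,4R,5S)-5-[4-(benzyloxy)-3-methoxyphenyl]-3,4-dimethyloxolan-2-yl]-2-methoxyphenoxy}-N-methoxy-N-methylpropanamide | CON(C)C(=O)[C@@H](C)Oc1ccc([C@@H]2O[C@H](c3ccc(OCc4ccccc4)c(OC)c3)[C@H](C)[C@H]2C)cc1OC | intermediate
22 | 1-(benzyloxy)-4-bromo-2-methoxybenzene | COc1cc(Br)ccc1OCc1ccccc1 | starting material
23 | [4-(benzyloxy)-3-methoxyphenyl]lithium (not isolated) | COc1cc([Li])ccc1OCc1ccccc1 | intermediate
24 | (2R)-1-[4-(benzyloxy)-3-methoxyphenyl]-2-{4-[(2R,3R,4R,5S)-5-[4-(benzyloxy)-3-methoxyphenyl]-3,4-dimethyloxolan-2-yl]-2-methoxyphenoxy}propan-1-one | COc1cc(C(=O)[C@@H](C)Oc2ccc([C@@H]3O[C@H](c4ccc(OCc5ccccc5)c(OC)c4)[C@H](C)[C@H]3C)cc2OC)ccc1OCc1ccccc1 | intermediate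
25 | (1R,2R)-1-[4-(benzyloxy)-3-methoxyphenyl]-2-{4-[(2R,3R,4R,5S)-5-[4-(benzyloxy)-3-methoxyphenyl]-3,4-dimethyloxolan-2-yl]-2-methoxyphenoxy}propan-1-ol | COc1cc([C@@H](O)[C@@H](C)Oc2ccc([C@@H]3O[C@H](c4ccc(OCc5ccccc5)c(OC)c4)[C@H](C)[C@H]3C)cc2OC)ccc1OCc1ccccc1 | intermediate
26 | (1R,2R)-1-(4-hydroxy-3-methoxyphenyl)-2-{4-[(2R,3R,4R,5S)-5-(4-hydroxy-3-methoxyphenyl)-3,4-dimethyloxolan-2-yl]-2-methoxyphenoxy}propan-1-ol | COc1cc([C@@H](O)[C@@H](C)Oc2ccc([C@@H]3O[C@H](c4ccc(O)c(OC)c4)[C@H](C)[C@H]3C)cc2OC)ccc1O | target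

**Step count**
Total: 17 steps. Longest linear sequence: 15 steps (1–4, 6–12, 14–17, from compound 1).

**Steps most likely to fail**

Step 6. The risk is ionisation of the AlCl3-activated cyclopropane to a free benzylic cation before the weakly nucleophilic aldehyde attacks, which would erode the inversion at C5; Lewis-acid cleavage of the silyl or benzyl ether is a second risk. The fallback sets out from 9 and 7 and returns at 11. NaBH4 reduction of 9 gives [3-methoxy-4-(prop-2-en-1-yloxy)phenyl]methanol F1. This alcohol, a far better nucleophile than the aldehyde, opens 7 under Sc(OTf)3 catalysis in CH2Cl2 by SN2 attack at the benzylic carbon with inversion, giving the γ-benzyloxy malonate F2. DDQ oxidation of the para-alkoxybenzylic ether C–H bond of F2 (oxidative C–H cyclisation of a benzylic ether onto a tethered carbon nucleophile) then generates oxocarbenium malonate 10 without a Lewis acid, and 10 closes to 11.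

Step 7. The risks are incomplete dealkoxycarbonylation of the hindered geminal diester, thermal [3,3] rearrangement of the allyl aryl ether at 150 °C, or loss of the silyl ether in hot wet DMSO. The fallback sets out from 11 and returns at 13. LiOH (one equivalent) in THF/MeOH/H2O at rt hydrolyses the less hindered ester to the malonic half-acid F3. F3 loses CO2 on warming in toluene at 100 °C to give the epimer mixture 12, and the same methoxide equilibration gives 13.

Step 16. The risk is poor facial selectivity, because chelation of the cation by the ketone and the guaiacyl ether oxygens competes with Felkin–Anh control and gives the erythro epimer. The fallback sets out from 21 and returns at 25, and sets the carbinol centre by C–C bond formation under chelate control instead. LiAlH4 in THF at −78 °C reduces amide 21 to (2R)-2-{4-[(2R,3R,4R,5S)-5-[4-(benzyloxy)-3-methoxyphenyl]-3,4-dimethyloxolan-2-yl]-2-methoxyphenoxy}propanal F4. [4-(Benzyloxy)-3-methoxyphenyl]magnesium bromide F5, made from 22 and magnesium, is added with MgBr2·OEt2 in CH2Cl2 at −78 °C. In the five-membered Cram chelate the aryl group is delivered to the aldehyde face next to the α-hydrogen, which should give the threo alcohol 25 directly.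

**Further compounds**
F1 | step 6 | [3-methoxy-4-(prop-2-en-1-yloxy)phenyl]methanol | C=CCOc1ccc(CO)cc1OC
F2 | step 6 | dimethyl 2-[(2S,3S)-3-[4-(benzyloxy)-3-methoxyphenyl]-1-[(tert-butyldiphenylsilyl)oxy]-3-{[3-methoxy-4-(prop-2-en-1-yloxy)phenyl]methoxy}propan-2-yl]propanedioate | C=CCOc1ccc(CO[C@H](c2ccc(OCc3ccccc3)c(OC)c2)[C@H](CO[Si](c2ccccc2)(c2ccccc2)C(C)(C)C)C(C(=O)OC)C(=O)OC)cc1OC
F3 | step 7 | (2S,4S,5S)-5-[4-(benzyloxy)-3-methoxyphenyl]-4-{[(tert-butyldiphenylsilyl)oxy]methyl}-3-(methoxycarbonyl)-2-[3-methoxy-4-(prop-2-en-1-yloxy)phenyl]oxolane-3-carboxylic acid (C3 configuration not assigned) | C=CCOc1ccc([C@@H]2O[C@H](c3ccc(OCc4ccccc4)c(OC)c3)[C@H](CO[Si](c3ccccc3)(c3ccccc3)C(C)(C)C)C2(C(=O)O)C(=O)OC)cc1OC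
F4 | step 16 | (2R)-2-{4-[(2R,3R,4R,5S)-5-[4-(benzyloxy)-3-methoxyphenyl]-3,4-dimethyloxolan-2-yl]-2-methoxyphenoxy}propanal | O=C[C@@H](C)Oc1ccc([C@@H]2O[C@H](c3ccc(OCc4ccccc4)c(OC)c3)[C@H](C)[C@H]2C)cc1OC
F5 | step 16 | [4-(benzyloxy)-3-methoxyphenyl]magnesium bromide | COc1cc([Mg]Br)ccc1OCc1ccccc1
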